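The numbers of this flask were drawn at random within sensible limits; the flask was simulated.

D.Q cannot go on rising for as long as Q is present, since Q both makes it from D and turns it into Q.D.Q.

    D + Q → J, rate k1*[D] as long as [Q] is above zero (k1 = 0.0061 s⁻¹)
    Q + D.Q → Q.D.Q (k2 = 0.0084 M⁻¹ s⁻¹)
    D + Q → D.Q (k3 = 0.010 M⁻¹ s⁻¹)

| flask | D | Q | remark | time |
|---|---|---|---|---|
| Tuesday's | 1.5 M | 1.65 M | one stirred flow tank at steady state, fed with the mixture as stated, mean residence time 2.5 min |  |
| Friday's | 1.5 M | 1.65 M (fed, over 2.00 min) | a stirred flask in which Q is dosed at a steady rate over 2.00 min without added volume, worked up at 2.5 min | 2.5 min |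
| Thursday's | 1.5 M | 1.65 M | everything together in a closed stirred flask, run for 2.5 min | 2.5 min |
| Saturday's | 1.5 M (fed, over 2.00 min) | 1.65 M | a stirred flask in which D is dosed at a steady rate over 2.00 min without added volume, worked up at 2.5 min | 2.5 min |

- the stated concentrations are those of everything mixed, before any reaction; amounts are the same in each set-up
- the feed brings no volume worth counting
- run time (Friday's): 2.5 min

* the set-up with the highest amount of D.Q at the outlet or at the end, in percent of the D put in ("none" if the first two lie within 2 percentage points) (Tuesday's / Friday's / Thursday's / Saturday's / none)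
* amount of D.Q at the outlet or at the end, in percent of the D put in, Tuesday's
* amount of D.Q at the outlet or at the end, in percent of the D put in, Friday's
* amount of D.Q at the outlet or at the end, in percent of the D put in, Thursday's
* amount of D.Q at the outlet or at the end, in percent of the D put in, Saturday's

**Turning ratio.** D.Q forms with constant 0.010 M⁻¹ s⁻¹ times [D][Q] and is lost with constant 0.0084 M⁻¹ s⁻¹ times [D.Q][Q]. Both rates carry [Q], so [Q] cancels from their comparison while Q remains. D.Q therefore rises while [D.Q]/[D] lies below the formation constant divided by the loss constant, and it turns at that value, the turning ratio 1.19. This is the selectivity factor of the pair, read upside down. The ring route also consumes D, but its constant does not enter the ratio.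

**Rough figure.** Take Thursday's closed flask. Hold [Q] at its charge, a crude pseudo-first-order view, and leave out the ring route. D then decays at 0.990 min⁻¹ and D.Q at 0.832 min⁻¹. The two-exponential curve for a product made and lost gives 25.6% of the D put in as D.Q at 2.5 min.

**The forecast.** The forecast names Thursday's as best, with 30.5% there, 26.3% for Saturday's, 18% for Friday's and 17.5% for Tuesday's. Its ground is that “D.Q forms fastest when D and Q are both high at once”. Its Thursday's figure stands higher than the rough figure above.

**The flask.** The simulation gives 30.4% for Thursday's, 26.4% for Saturday's, 18.0% for Friday's and 17.6% for Tuesday's, so Thursday's leads. In Thursday's flask, at the charged [Q], D has a half-life of 0.70 min by step 3 alone and D.Q one of 0.83 min by step 2 alone, longer by the turning ratio of 1.19. Saturday's [D] peaks at 0.670 M, where the ratio puts a ceiling on [D.Q] of 0.797 M, and Saturday's D.Q ends lower than that, at 0.396 M.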